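**Plan**
- Retrosynthesis: cut the aroyl C(=O)–O2 bond, then the glycerol C1–C2 bond (lithiation–borylation), then O–C1 (alkoxide + bromomethylboronate). In the chain, cut C2'–C3' with the 4'E alkene (Johnson–Claisen) and C4'–C5' (vinyl Grignard).
- Forward: octadienal → vinyl carbinol → [3,3] → trienoate → trienol 7 → α-alkoxymethyl boronate 10; union with lithiated ester 13 and oxidation give 16; acylation at O2; double desilylation. No ring is formed; the arene is bought.
- Enabling feature: the O–C1H2–C2H(O)–C3H2–O array. C1 is an oxygen-bearing CH2 that can sit on boron; C2 is a carbinol CH that can be a carboxylate-bearing lithio carbenoid and later takes its oxygen from the C–B bond.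
- Stereochemistry: C2 comes from (+)-sparteine-mediated removal of one enantiotopic hydrogen, relayed by retention (C–B formation), inversion (1,2-shift) and retention (C–B → C–O). The 6'E,8'E alkenes are bought with the dienal; 4'E comes from the chair Claisen.
- The key event leaves the three glycerol oxygens differentiated (O1 ether, O2 free OH, O3 silyl ether), so the aroyl group goes onto O2 without diol differentiation.

Key step: step 6

Assumption: the sense of deprotonation known for primary alkyl 2,4,6-triisopropylbenzoates (the (−)-sparteine complex removes the pro-S hydrogen) is taken to hold for the β-silyloxy ester 12, so (+)-sparteine is used; all triene compounds are handled cold, under argon, in the dark.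

**Step 1**
Reactants: 1 (2E,4E)-octa-2,4-dienal; 2 vinylmagnesium bromide
Product: 3 (4E,6E)-deca-1,4,6-trien-3-ol (racemic)
Conditions: THF, −78 → 0 °C; then H2O
Reagents that add atoms: none
Why: Grignard 1,2-addition to the aldehyde carbonyl (no conjugate addition expected from the hard nucleophile); the new carbinol centre is racemic and is consumed in step 2.

**Step 2**
Reactants: 3 (4E,6E)-deca-1,4,6-trien-3-ol; 4 triethyl orthoacetate
Product: 6 ethyl (4E,6E,8E)-dodeca-4,6,8-trienoate, via ketene acetal 5 (not isolated)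
Conditions: MeC(OEt)3 (excess), EtCO2H (cat.), 138 °C, EtOH distilled off
Reagents that add atoms: none
Why: Johnson–Claisen rearrangement: exchange and loss of ethanol give ketene acetal 5, whose chair [3,3] shift across the unsubstituted vinyl terminus (dienyl group equatorial) should form C2'–C3' and the new 4E alkene in conjugation with the diene.

**Step 3**
Reactants: 6 ethyl (4E,6E,8E)-dodeca-4,6,8-trienoate
Product: 7 (4E,6E,8E)-dodeca-4,6,8-trien-1-ol
Conditions: LiAlH4, Et2O, 0 °C; then H2O/aq NaOH work-up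
Reagents that add atoms: none
Why: hydride reduction of the isolated ester to the primary alcohol; the unactivated triene is inert to LiAlH4.

**Step 4**
Reactants: 7 (4E,6E,8E)-dodeca-4,6,8-trien-1-ol; 8 2-(bromomethyl)-4,4,5,5-tetramethyl-1,3,2-dioxaborolane
Product: 10 2-({[(4E,6E,8E)-dodeca-4,6,8-trien-1-yl]oxy}methyl)-4,4,5,5-tetramethyl-1,3,2-dioxaborolane, via sodium alkoxide 9 (not isolated)
Conditions: NaH, THF, 0 °C → rt; then 8, THF/DMSO, rt
Reagents that add atoms: none
Why: Matteson-type O-alkylation, in which the alkoxide adds to boron and shifts from B to C with loss of bromide, the standard entry to α-alkoxymethyl pinacol boronates.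

**Step 5**
Reactants: 11 2-[(tert-butyldimethylsilyl)oxy]ethan-1-ol
Product: 12 2-[(tert-butyldimethylsilyl)oxy]ethyl 2,4,6-tri(propan-2-yl)benzoate
Conditions: 2,4,6-triisopropylbenzoic acid, PPh3, DIAD, THF, 0 °C → rt
Reagents that add atoms: 2,4,6-triisopropylbenzoic acid, CC(C)c1cc(C(C)C)c(C(=O)O)c(C(C)C)c1
Why: Mitsunobu esterification of a primary alcohol with the hindered acid, the usual route to primary alkyl triisopropylbenzoates; the neutral conditions leave the silyl ether in place.

**Step 6**
Reactants: 12 2-[(tert-butyldimethylsilyl)oxy]ethyl 2,4,6-tri(propan-2-yl)benzoate (slight excess over s-BuLi); 10 the α-alkoxymethyl boronate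
Product: 16 (2R)-1-[(tert-butyldimethylsilyl)oxy]-3-{[(4E,6E,8E)-dodeca-4,6,8-trien-1-yl]oxy}propan-2-ol, via lithiated ester 13 (not isolated), via boronate complex 14 (not isolated), via secondary boronic ester 15 (not isolated)
Conditions: s-BuLi, (+)-sparteine, Et2O, −78 °C; then 10, −78 → 35 °C; then NaBO3·4H2O, THF/H2O, rt
Reagents that add atoms: sodium perborate tetrahydrate, O.O.O.O.O.O.[Na+].[Na+].O[B-]1(O)OO[B-](O)(O)OO1
Why: The ester carbonyl directs s-BuLi·(+)-sparteine to the OCH2 group of 12 and the diamine selects the pro-R hydrogen, giving the (R)-lithio ester 13, which should hold its configuration at −78 °C. Boronate 10 traps 13 at boron with retention (complex 14); on warming, the α-alkoxymethyl group shifts from B to C antiperiplanar to the departing carboxylate (inversion), a stereospecific 1,2-metallate rearrangement that forms C1–C2 and gives 15, and perborate then replaces B by OH with retention. The closest known reaction type is lithiation–borylation–oxidation of primary alkyl triisopropylbenzoates with pinacol boronic esters, together with the Matteson homologation of α-alkoxymethyl boronates. No ring is closed. The C2 stereocentre is controlled by the chiral diamine in the deprotonation and then by the stereospecificity of each later event. The step needs lithiation at OCH2–O(acyl) and not at OCH2–OSi (carbonyl direction), survival of the β-silyloxy carbanion (−78 °C, bulky and poorly coordinating silyl ether), and migration of the only carbon ligand on boron with carboxylate rather than alkoxide as leaving group; the triene meets no alkyllithium because s-BuLi is consumed before 10 is added.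

**Step 7**
Reactants: 17 4-hydroxybenzoic acid
Product: 19 4-[(tert-butyldimethylsilyl)oxy]benzoic acid, via silyl ester 18 (not isolated)
Conditions: TBSCl, imidazole, DMF, rt; then AcOH/THF/H2O, rt
Reagents that add atoms: tert-butyldimethylsilyl chloride, CC(C)(C)[Si](C)(C)Cl
Why: silylation of both acidic OH groups, then selective hydrolysis of the labile silyl ester under mild aqueous acid, to which the aryl silyl ether is stable.

**Step 8**
Reactants: 16 the (2R)-alcohol; 19 4-[(tert-butyldimethylsilyl)oxy]benzoic acid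
Product: 20 (2R)-1-[(tert-butyldimethylsilyl)oxy]-3-{[(4E,6E,8E)-dodeca-4,6,8-trien-1-yl]oxy}propan-2-yl 4-[(tert-butyldimethylsilyl)oxy]benzoate
Conditions: DCC, DMAP (cat.), CH2Cl2, 0 °C → rt
Reagents that add atoms: none
Why: Steglich esterification of the secondary alcohol; the C2–O bond is not broken, so the configuration is kept, and the absence of strong base disfavours 1,2-silyl migration.

**Step 9**
Reactants: 20 the bis-silyl ester
Product: 21 (2S)-1-{[(4E,6E,8E)-dodeca-4,6,8-trien-1-yl]oxy}-3-hydroxypropan-2-yl 4-hydroxybenzoate (target)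
Conditions: HF·pyridine, pyridine, THF, 0 °C → rt; work-up at pH 7, cold
Reagents that add atoms: none
Why: fluoride-mediated cleavage of both Si–O bonds under pyridine-buffered, weakly acidic conditions in which no alkoxide forms, so the aroyl group should stay on O2; the descriptor changes from R to S only because CH2OH ranks below CH2OR once silicon is gone.

**Compound list**
1 | (2E,4E)-octa-2,4-dienal | CCC/C=C/C=C/C=O | starting material
2 | vinylmagnesium bromide | C=C[Mg]Br | starting material
3 | (4E,6E)-deca-1,4,6-trien-3-ol (racemic) | CCC/C=C/C=C/C(O)C=C | intermediate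
4 | triethyl orthoacetate | CC(OCC)(OCC)OCC | starting material
5 | (4E,6E)-3-[(1-ethoxyethenyl)oxy]deca-1,4,6-triene (ketene acetal) | CCC/C=C/C=C/C(OC(=C)OCC)C=C | intermediate
6 | ethyl (4E,6E,8E)-dodeca-4,6,8-trienoate | CCC/C=C/C=C/C=C/CCC(=O)OCC | intermediate
7 | (4E,6E,8E)-dodeca-4,6,8-trien-1-ol | CCC/C=C/C=C/C=C/CCCO | intermediate
8 | 2-(bromomethyl)-4,4,5,5-tetramethyl-1,3,2-dioxaborolane | BrCB1OC(C)(C)C(C)(C)O1 | starting material
9 | sodium (4E,6E,8E)-dodeca-4,6,8-trien-1-olate | CCC/C=C/C=C/C=C/CCC[O-].[Na+] | intermediate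
10 | 2-({[(4E,6E,8E)-dodeca-4,6,8-trien-1-yl]oxy}methyl)-4,4,5,5-tetramethyl-1,3,2-dioxaborolane | CCC/C=C/C=C/C=C/CCCOCB1OC(C)(C)C(C)(C)O1 | intermediate
11 | 2-[(tert-butyldimethylsilyl)oxy]ethan-1-ol | CC(C)(C)[Si](C)(C)OCCO | starting material
12 | 2-[(tert-butyldimethylsilyl)oxy]ethyl 2,4,6-tri(propan-2-yl)benzoate | CC(C)(C)[Si](C)(C)OCCOC(=O)c1c(C(C)C)cc(C(C)C)cc1C(C)C | intermediate
13 | (1R)-2-[(tert-butyldimethylsilyl)oxy]-1-lithioethyl 2,4,6-tri(propan-2-yl)benzoate (as its (+)-sparteine complex) | CC(C)(C)[Si](C)(C)OC[C@@H]([Li])OC(=O)c1c(C(C)C)cc(C(C)C)cc1C(C)C | intermediate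
14 | lithium [(1R)-2-[(tert-butyldimethylsilyl)oxy]-1-{[2,4,6-tri(propan-2-yl)benzoyl]oxy}ethyl]({[(4E,6E,8E)-dodeca-4,6,8-trien-1-yl]oxy}methyl)(2,3-dimethylbutane-2,3-diolato)borate | [Li+].CCC/C=C/C=C/C=C/CCCOC[B-]1(OC(C)(C)C(C)(C)O1)[C@H](CO[Si](C)(C)C(C)(C)C)OC(=O)c1c(C(C)C)cc(C(C)C)cc1C(C)C | intermediate
15 | 2-[(2R)-1-[(tert-butyldimethylsilyl)oxy]-3-{[(4E,6E,8E)-dodeca-4,6,8-trien-1-yl]oxy}propan-2-yl]-4,4,5,5-tetramethyl-1,3,2-dioxaborolane | CCC/C=C/C=C/C=C/CCCOC[C@H](CO[Si](C)(C)C(C)(C)C)B1OC(C)(C)C(C)(C)O1 | intermediate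
16 | (2R)-1-[(tert-butyldimethylsilyl)oxy]-3-{[(4E,6E,8E)-dodeca-4,6,8-trien-1-yl]oxy}propan-2-ol | CCC/C=C/C=C/C=C/CCCOC[C@H](CO[Si](C)(C)C(C)(C)C)O | intermediate
17 | 4-hydroxybenzoic acid | OC(=O)c1ccc(O)cc1 | starting material
18 | tert-butyldimethylsilyl 4-[(tert-butyldimethylsilyl)oxy]benzoate | CC(C)(C)[Si](C)(C)OC(=O)c1ccc(O[Si](C)(C)C(C)(C)C)cc1 | intermediate
19 | 4-[(tert-butyldimethylsilyl)oxy]benzoic acid | CC(C)(C)[Si](C)(C)Oc1ccc(cc1)C(O)=O | intermediate
20 | (2R)-1-[(tert-butyldimethylsilyl)oxy]-3-{[(4E,6E,8E)-dodeca-4,6,8-trien-1-yl]oxy}propan-2-yl 4-[(tert-butyldimethylsilyl)oxy]benzoate | CCC/C=C/C=C/C=C/CCCOC[C@H](CO[Si](C)(C)C(C)(C)C)OC(=O)c1ccc(O[Si](C)(C)C(C)(C)C)cc1 | intermediate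
21 | (2S)-1-{[(4E,6E,8E)-dodeca-4,6,8-trien-1-yl]oxy}-3-hydroxypropan-2-yl 4-hydroxybenzoate | CCC/C=C/C=C/C=C/CCCOC[C@H](CO)OC(=O)c1ccc(O)cc1 | target

**Step count and risks**
Total steps: 9. Longest linear sequence: 7 (steps 1, 2, 3, 4, 6, 8, 9).

Step 6 is the most likely to fail. The lithiated ester may lose silanolate by β-elimination before it is borylated; coordination of the β-oxygen may erode the enantioselectivity of the deprotonation; and the 1,2-shift of the electron-poor α-alkoxymethyl group may be slow, so that the boronate complex reverts or decomposes. The fallback replaces the C–C union by a chiral-pool C–O union. It sets out from 7, which is mesylated (MsCl, Et3N, CH2Cl2) to (4E,6E,8E)-dodeca-4,6,8-trien-1-yl methanesulfonate F1. The sodium alkoxide of commercial (R)-solketal, [(4R)-2,2-dimethyl-1,3-dioxolan-4-yl]methanol (NaH, DMF), is alkylated with F1 to give (4R)-4-({[(4E,6E,8E)-dodeca-4,6,8-trien-1-yl]oxy}methyl)-2,2-dimethyl-1,3-dioxolane F2. Mild hydrolysis (80% aq AcOH, 40 °C) gives (2S)-3-{[(4E,6E,8E)-dodeca-4,6,8-trien-1-yl]oxy}propane-1,2-diol F3. Selective silylation of the primary hydroxyl (TBSCl, imidazole, CH2Cl2, −20 °C) brings the route back at 16.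

Step 9 is the second risk. Once the O3 hydroxyl is set free the aroyl group may shift from O2 to O3, and the alkyl silyl ether may cleave far more slowly than the aryl one, which lengthens the exposure. The fallback unmasks O3 enzymatically at neutral pH. It sets out from 16, which is desilylated with TBAF in THF before any ester is present, to give the diol that the first fallback calls F3. A lipase (immobilised Candida antarctica lipase B, vinyl acetate, MTBE) should acetylate only the primary hydroxyl, giving (2R)-3-{[(4E,6E,8E)-dodeca-4,6,8-trien-1-yl]oxy}-2-hydroxypropyl acetate F4. Steglich esterification with commercial 4-acetoxybenzoic acid (DCC, DMAP) gives (2R)-1-(acetyloxy)-3-{[(4E,6E,8E)-dodeca-4,6,8-trien-1-yl]oxy}propan-2-yl 4-(acetyloxy)benzoate F5. Lipase-catalysed ethanolysis (same enzyme, EtOH, MTBE, rt) should remove the primary and the phenolic acetate but not the hindered secondary aroyl ester, and so arrives at 21.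

Step 2 is the third risk. The doubly allylic alcohol may ionise or transpose under acid and heat, the [3,3] shift may partly run across the dienyl terminus, and the triene may isomerise or oligomerise at 138 °C. The fallback builds the 4E alkene by Julia–Kocienski olefination and sets out from 1. Commercial 4-[(tert-butyldimethylsilyl)oxy]butan-1-ol and 1-phenyl-1H-tetrazole-5-thiol (PPh3, DIAD) give 5-({4-[(tert-butyldimethylsilyl)oxy]butyl}sulfanyl)-1-phenyl-1H-tetrazole F6, which is oxidised (m-CPBA, NaHCO3) to 5-({4-[(tert-butyldimethylsilyl)oxy]butyl}sulfonyl)-1-phenyl-1H-tetrazole F7. The potassium salt of F7 (KHMDS, DME, −60 °C) is combined with 1 to give tert-butyl{[(4E,6E,8E)-dodeca-4,6,8-trien-1-yl]oxy}dimethylsilane F8. TBAF in THF then returns the route at 7.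

**Further compounds**
F1 | step 6 | (4E,6E,8E)-dodeca-4,6,8-trien-1-yl methanesulfonate | CCC/C=C/C=C/C=C/CCCOS(C)(=O)=O
F2 | step 6 | (4R)-4-({[(4E,6E,8E)-dodeca-4,6,8-trien-1-yl]oxy}methyl)-2,2-dimethyl-1,3-dioxolane | CCC/C=C/C=C/C=C/CCCOC[C@@H]1COC(C)(C)O1
F3 | step 6 | (2S)-3-{[(4E,6E,8E)-dodeca-4,6,8-trien-1-yl]oxy}propane-1,2-diol | CCC/C=C/C=C/C=C/CCCOC[C@H](CO)O
F4 | step 9 | (2R)-3-{[(4E,6E,8E)-dodeca-4,6,8-trien-1-yl]oxy}-2-hydroxypropyl acetate | CCC/C=C/C=C/C=C/CCCOC[C@H](COC(C)=O)O
F5 | step 9 | (2R)-1-(acetyloxy)-3-{[(4E,6E,8E)-dodeca-4,6,8-trien-1-yl]oxy}propan-2-yl 4-(acetyloxy)benzoate | CCC/C=C/C=C/C=C/CCCOC[C@H](COC(C)=O)OC(=O)c1ccc(OC(C)=O)cc1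
F6 | step 2 | 5-({4-[(tert-butyldimethylsilyl)oxy]butyl}sulfanyl)-1-phenyl-1H-tetrazole | CC(C)(C)[Si](C)(C)OCCCCSc1nnnn1-c1ccccc1
F7 | step 2 | 5-({4-[(tert-butyldimethylsilyl)oxy]butyl}sulfonyl)-1-phenyl-1H-tetrazole | CC(C)(C)[Si](C)(C)OCCCCS(=O)(=O)c1nnnn1-c1ccccc1
F8 | step 2 | tert-butyl{[(4E,6E,8E)-dodeca-4,6,8-trien-1-yl]oxy}dimethylsilane | CCC/C=C/C=C/C=C/CCCO[Si](C)(C)C(C)(C)C
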